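The numbers in the tables were generated by integration with constants of no real substance; the scatter is artificial.

This closed, stirred vessel gets one charge of D on X and is read at the end, so the choice for the next run is how much D goes in.

| flask | X | D | remark | time |
|---|---|---|---|---|
| grey | 0.065 M | 0.63 equiv | run made earlier |  |
| amber | 0.065 M | 4.1 equiv | run made earlier |  |
| ash | 0.065 M | 0.500 equiv |  | 30 h |
| birch | 0.065 M | 2.00 equiv |  | 30 h |
| oak | 0.065 M | 3.00 equiv |  | 30 h |

- grey (time / h: Q / %): 1.00: 2.8; 3.00: 7.5; 5.00: 10.1; 8.00: 13.6; 12.0: 16.5; 15.0: 18.6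
- amber (time / h: Q / %): 1.00: 14.0; 3.00: 27.6; 5.00: 31.5; 8.00: 31.2; 12.0: 25.1; 15.0: 21.0

(scatter of a reading: 0.5 percentage points)

- Q at the end, in percent of the X charged, for each flask in turn (ash, birch, oak)

- a species is counted by the X in it: one G counts as two
- amounts and yields of Q count G too
- the earlier runs were read with a standard deviation of 0.5 percentage points
- steps thought possible: X + D -> Q + Z; D + Q -> J + Z; X + Q <-> G; X + Z -> E; D <-> L
- in an amount of Q, one G counts as one Q

Take the symmetric case as the zero of your scale: X goes to Q and Q goes to J with equal constants, a selectivity factor of one, each step first order in D. Q then tops out at 36.8% of the X charged, and grey's first reading, 2.8% after 1.00 h on 0.63 equiv, gives 22.5 h for the peak dose, the equivalents of D times the hours at which Q tops out.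

Divided by amber's charge it gives 5.49 h, and amber reads 31.5% at 5.00 h and 31.2% at 8.00 h. That top reading lies below the symmetric height.

The peak times are 45.0 h for ash, 11.3 h for birch and 7.50 h for oak, so at 30 h birch and oak stand past the top. Birch's final dose equals amber's at 14.6 h, and amber read 21.0% at 15.0 h, so I put birch there. Oak's equals amber's at 22.0 h, beyond the readings, on a curve still falling, so I drop oak. Grey's last reading is 0.674 of the symmetric curve at its dose; the same factor puts ash at 23.1%. I would charge ash, by a thin margin.

The forecast gives 20%, 29% and 23% for ash, birch and oak, putting birch ahead of ash, and remarks: “Grey slows faster late than this simple model predicts”.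

    X + D → Q + Z (k = 1.80 × 10⁻⁴ L mol⁻¹ s⁻¹)
    D + Q → J + Z (k = 3.10 × 10⁻⁴ L mol⁻¹ s⁻¹)
    X + Q ⇌ G, settled at all times (K = 37.0 L mol⁻¹)
    X + Z → E (k = 3.70 × 10⁻⁴ L mol⁻¹ s⁻¹)
    D ⇌ L (K = 2.00, k = 7.30 × 10⁻⁶ s⁻¹)

Birch ends at 24.0%, above ash at 20.1%, with oak at 14.6%. Birch, peak time 11.3 h, fell from 30.0% at 15.0 h to 24.0%, and oak, peak time 7.50 h, from 26.8% to 14.6%; ash, peak time 45.0 h, rose from 15.9% to 20.1%, short of my 23.1%. In ash, X + D took X 1.7 times as fast as X + Z at 7.54 h. At 30.0 h that ratio had dropped to 0.55, with X at 51.3%.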